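The constant I want from the earlier runs is one turnover, and it rests on two amounts: the catalyst charged and the impurity charged.

| flask | substrate | partner | free catalyst | impurity | remark |
|---|---|---|---|---|---|
| winter | 0.15 M | 5 equiv | 0.31 mol% | 0.30 mM | run made earlier |
| spring | 0.15 M | 5 equiv | 1.2 mol% | 0.30 mM | run made earlier |
| dawn | 0.15 M | 5 equiv | 0.62 mol% | 0.45 mM | run made earlier |
| flask | 0.15 M | 5.00 equiv | 0.62 mol% | 0.30 mM |  |

| run | time / min | product / % |
|---|---|---|
| winter | 1.00 | 2 |
| winter | 2.00 | 3 |
| winter | 3.00 | 5 |
| winter | 4.00 | 6 |
| winter | 5.00 | 5 |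
| winter | 6.00 | 9 |
| spring | 0.500 | 8 |
| spring | 0.833 | 9 |
| spring | 1.33 | 14 |
| spring | 2.00 | 19 |
| spring | 4.00 | 38 |
| spring | 6.00 | 57 |
| dawn | 1.33 | 6 |
| dawn | 2.50 | 9 |
| dawn | 4.00 | 12 |
| dawn | 5.00 | 18 |
| dawn | 6.00 | 19 |

(standard deviation of a reading: 1.5 percentage points)

* apparent order in partner when 20% of the substrate are converted (percent change of the rate of making product for one percent more partner charged)

From the winter run to the spring run the catalyst charge rises 3.87-fold, but the mean rate read over the first 6.00 min goes from 0.00225 M min⁻¹ to 0.0143 M min⁻¹, a 6.36-fold rise, so the rate as read grows faster than the charge. I read this as each impurity removing one catalyst from the round. What remains is working catalyst, 1.50 mM in the spring run. Dividing the spring mean rate by it gives a reading of 9.50 min⁻¹, the turnover of one working catalyst. In this flask the impurity takes 32.3% of the charge, which leaves 0.630 mM working, so I expect a rate of 0.00598 M min⁻¹.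

The spring slope reads 0.0142 M min⁻¹ up to 2.00 min and 0.0143 M min⁻¹ after it, while by 6.00 min partner has fallen by 11.4% of its charge, reckoned as one partner per product. I lean towards an order in partner nearer zero than one, but as a guess: these slopes carry the scatter of the readings, and no earlier run changes the partner charge. The forecast gives 0.5: “So this is a guess: about 0.5, spanning 0–1.”

The simulation gives 0.0025 for this flask.

    catalyst intermediate B ⇌ released group + catalyst intermediate C (K = 9.10 M, k = 0.210 s⁻¹)
    partner + catalyst intermediate A → catalyst intermediate B (k = 95.0 M⁻¹ s⁻¹)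
    catalyst intermediate C → free catalyst + product (k = 23.0 s⁻¹)
    free catalyst + impurity → spent catalyst (k = 380 M⁻¹ s⁻¹)
    substrate + free catalyst → catalyst intermediate A (k = 6.40 M⁻¹ s⁻¹)

At 6.00 min this flask holds 0.161% of its catalyst as catalyst intermediate A, the form that meets partner, against 51.8% as catalyst intermediate B, the resting state. The rate at 20% conversion is 0.00618 M min⁻¹, against the 0.00598 M min⁻¹ from the turnover. In the dawn run, with 0.480 mM working, the turnover gives 18.2% product at 6.00 min, and the reading there is 19%.

(The readings were computed with made-up constants, and the scatter is random.)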